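**Strategy**

The synthesis rests on closing ring B (C5–C10) last through its most congested bond, C9–C10. Rings C, D and E are first built as a spiro block by oxidative dearomatisation of a para-phenol and oxa-Michael closure; ring C is desymmetrised and made quaternary at C8, and a 2,6,6-trimethylcyclohexenyl ketone (ring A, C6 carbonyl) is attached through C7, so that rings A and C are joined only by C6–C7–C8. In the key step a C9 vinyl radical of ring C adds 6-endo to C10 of this enone, forming ring B, the C10 quaternary centre and the C6 ketone at once; it exploits the C6 oxygen, which makes C10 (β to C6) the acceptor.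

Key step: step 12

Remark: locants follow terpenoid-style numbering (ring A = C1–C5, C10; ring B = C5–C10 with the acetate on C6; ring C = C8, C9, C11–C14 with spiro C13; ring D = O–C13–C5'–C4'–C3'; ring E = C1'–C6' with C1' ketone, C2' methyl, C4' hydroxyl). Compounds 16 and 18 are racemic; their stereocentre is destroyed in step 11.

**Route**

Step 1
Reactants: 1 4-methoxy-2-methylphenol
Product: 2 4,4-dimethoxy-2-methylcyclohexa-2,5-dien-1-one
Conditions: PhI(OAc)2, MeOH, 0 °C
Reagents that add atoms: methanol, CO
Why: Hypervalent-iodine oxidative dearomatisation of a para-methoxyphenol in methanol traps the phenoxonium ion at C4 as the quinone monoketal, and no stereocentre is formed.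

Step 2
Reactants: 2 4,4-dimethoxy-2-methylcyclohexa-2,5-dien-1-one; 3 4-hydroxyphenylboronic acid
Product: 4 (5S)-5-(4-hydroxyphenyl)-4,4-dimethoxy-2-methylcyclohex-2-en-1-one
Conditions: [Rh(OH)(cod)]2 (cat.), (S)-BINAP, KOH (cat.), dioxane–H2O, 40 °C
Reagents that add atoms: none
Why: Hayashi–Miyaura rhodium-catalysed asymmetric conjugate addition should deliver the aryl group to the unsubstituted enone carbon (future C5') rather than to the methyl-bearing enone, and (S)-BINAP, the ligand that gives (S)-3-arylcyclohexanones, sets C5'.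

Step 3
Reactants: 4 (5S)-5-(4-hydroxyphenyl)-4,4-dimethoxy-2-methylcyclohex-2-en-1-one
Product: 6 spiro keto dienone (rings C/D/E; C1' ketone; C4' dimethyl ketal), via para-quinol 5 (not isolated)
Conditions: PhI(OAc)2, NaHCO3, MeCN–H2O, 0 °C; then DBU (cat.), CH2Cl2, rt
Reagents that add atoms: water, O
Why: Phenol oxidation in aqueous acetonitrile gives the para-quinol, whose tertiary hydroxyl then adds to C3' of the enone (oxa-Michael, 5-exo-trig), closing ring D cis across C3'/C5' by tether constraint and leaving the C2' methyl equatorial under equilibrating conditions, while C13 is not yet stereogenic because ring C is symmetric.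

Step 4
Reactants: 6 spiro keto dienone
Product: 7 C1' alcohol of 6
Conditions: NaBH4, MeOH–CH2Cl2, −78 °C
Reagents that add atoms: none
Why: Borohydride should reduce the saturated C1' ketone much faster than the cross-conjugated dienone (chemoselective 1,2-reduction), hydride entering from the exo face, and the carbinol configuration is immaterial because C1' returns to a ketone in step 17.

Step 5
Reactants: 7 C1' alcohol of 6
Product: 8 C1' triethylsilyl ether
Conditions: Et3SiOTf, 2,6-lutidine, CH2Cl2, 0 °C
Reagents that add atoms: triethylsilyl trifluoromethanesulfonate, CC[Si](CC)(CC)OS(=O)(=O)C(F)(F)F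
Why: Silyl triflate silylation masks the hindered C1' alcohol so that ring E survives the hydride, amide-base and organometallic steps.

Step 6
Reactants: 8 C1' triethylsilyl ether
Product: 10 mono-alkylated enone (Weinreb amide side chain on C8), via lithium enolate 9 (not isolated)
Conditions: LiBH(s-Bu)3, THF, −78 °C; then BrCH2C(O)N(OMe)Me, DMPU, −78 to −20 °C
Reagents that add atoms: 2-bromo-N-methoxy-N-methylacetamide, CON(C)C(=O)CBr
Why: In this Ganem-type conjugate reduction–alkylation the bulky hydride should attack the β-carbon of the exposed exo enone arm (the arm syn to C4', the endo arm being buried under the C2'–C1'–C6' bridge and its silyl ether), which makes C13 stereogenic in the required sense, and the enolate is then alkylated at C8 (C8 configuration immaterial here).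

Step 7
Reactants: 10 mono-alkylated enone
Product: 12 C8-quaternary enone, via lithium dienolate 11 (not isolated)
Conditions: LiN(i-Pr)2, THF, −78 °C; then MeI, −78 to −40 °C
Reagents that add atoms: iodomethane, CI
Why: Kinetic α'-deprotonation of the remaining enone and enolate methylation create the C8 quaternary centre, iodomethane approaching the flattened dienolate from the face of the small ring-D oxygen (anti to the C5' branch on C13) so that the methyl ends cis to the C13–O bond.

Step 8
Reactants: 12 C8-quaternary enone
Product: 13 saturated C9 ketone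
Conditions: H2 (3 bar), RhCl(PPh3)3 (cat.), PhH–EtOH, rt
Reagents that add atoms: none
Why: Homogeneous hydrogenation with RhCl(PPh3)3 should saturate the disubstituted C11=C12 enone bond without hydrogenolysis of the allylic C13–O bond.

Step 9
Reactants: 13 saturated C9 ketone
Product: 15 C9 vinyl iodide, via hydrazone 14 (not isolated)
Conditions: N2H4·H2O, Et3N, EtOH, 80 °C; then I2, tetramethylguanidine, THF, 0 °C
Reagents that add atoms: iodine, II
Why: In the Barton vinyl iodide synthesis the hydrazone of the α-quaternary C9 ketone is oxidised by iodine and can eliminate only towards C11, giving the C9 iodoalkene regiospecifically, as with 17-ketosteroids.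

Step 10
Reactants: 16 2,2,6-trimethylcyclohexanone; 17 2,4,6-triisopropylbenzenesulfonohydrazide
Product: 18 2,2,6-trimethylcyclohexanone trisylhydrazone
Conditions: HCl (cat.), MeOH, rt
Reagents that add atoms: none
Why: Acid-catalysed hydrazone condensation gives the Shapiro precursor of ring A.

Step 11
Reactants: 18 2,2,6-trimethylcyclohexanone trisylhydrazone; 15 C9 vinyl iodide
Product: 21 seco-B iodo enone, via vinyllithium 19 (not isolated), via organocerium 20 (not isolated)
Conditions: n-BuLi (2.05 equiv), THF, −78 to 0 °C; CeCl3, −78 °C; then 15, −78 to 0 °C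
Reagents that add atoms: none
Why: The Shapiro reaction (only the C–H next to the methyl-bearing carbon can be removed) gives the tetrasubstituted vinyllithium, transmetalation to the less basic organocerium avoids iodine–lithium exchange, and acylation by the Weinreb amide stops at the C6 ketone through the chelated tetrahedral intermediate.

Step 12
Reactants: 21 seco-B iodo enone
Product: 22 ring-B-closed 9(11)-ene 6-ketone
Conditions: Bu3SnH (slow addition), AIBN, PhH (high dilution), 80 °C; then DBU (cat.), CH2Cl2, rt
Reagents that add atoms: none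
Why: The tributyltin radical abstracts iodine to give the bent σ-vinyl radical at C9, which bonds to C10 of the enone either directly or by 5-exo attack at C5 followed by a 1,2-vinyl shift through the cyclopropylcarbinyl radical, and the resulting tertiary α-keto radical at C5 is reduced by the stannane. The closest known reaction type is the Stork vinyl radical cyclisation onto an α,β-unsaturated ketone, and ring B is closed in the 6-endo-trig mode. C10 is controlled by the tether: the new bond forms in the plane of the C9=C11 double bond while C7–C6–C5 reaches C10 from the face of ring C opposite the C8 methyl, and because the C10 methyl is cis to C6 on the tetrasubstituted alkene it must end on the face of the C8 methyl, with C1 equatorial on ring B. C5 receives its hydrogen from the β face, anti to the axial methyl groups, and as an α-keto centre it converges on the trans-fused epimer with DBU. C9 stays sp2 and is set in step 13. The step needs ring closure to outrun direct reduction of the vinyl radical, which high dilution and slow stannane addition should secure, the α-keto radical being the thermodynamic sink.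

Step 13
Reactants: 22 ring-B-closed 9(11)-ene 6-ketone
Product: 23 saturated 6-ketone
Conditions: Mn(dpm)3 (cat.), PhSiH3, t-BuOOH, i-PrOH, rt
Reagents that add atoms: none
Why: Shenvi hydrogen-atom-transfer hydrogenation of the hindered trisubstituted C9=C11 alkene should deliver hydrogen to the tertiary C9 radical from the β face, opposite the axial C8 and C10 methyl groups, giving the thermodynamically favoured trans B/C fusion.

Step 14
Reactants: 23 saturated 6-ketone
Product: 24 C6 axial alcohol
Conditions: LiAlH4, THF, −20 °C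
Reagents that add atoms: none
Why: Hydride reduction of the C6 ketone from the β face (the α face is screened by the axial C4, C8 and C10 methyl groups) should give the axial alcohol, as with 6-oxo-5α-steroids.

Step 15
Reactants: 24 C6 axial alcohol
Product: 25 C6 acetate
Conditions: Ac2O, DMAP, Et3N, CH2Cl2, 40 °C
Reagents that add atoms: acetic anhydride, CC(=O)OC(C)=O
Why: DMAP-catalysed acylation esterifies the hindered axial alcohol while every other oxygen is masked.

Step 16
Reactants: 25 C6 acetate
Product: 26 C1' alcohol C4' ketone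
Conditions: 2 M aq. HCl, THF, 40 °C
Reagents that add atoms: water, O
Why: Acid hydrolysis removes the silyl ether and the dimethyl ketal in one operation while the hindered acetate survives.

Step 17
Reactants: 26 C1' alcohol C4' ketone
Product: 27 C1',C4' diketone
Conditions: Dess–Martin periodinane, CH2Cl2, rt
Reagents that add atoms: none
Why: Dess–Martin oxidation of the only carbinol restores the C1' ketone, with the C2' methyl staying equatorial.

Step 18
Reactants: 27 C1',C4' diketone
Product: 28 CNP0188572.2 (target)
Conditions: NaBH4 (limiting), MeOH–CH2Cl2, −78 °C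
Reagents that add atoms: none
Why: In this chemoselective borohydride reduction the strained, α-alkoxy bridging C4' ketone should be more electrophilic than the hindered C1' ketone, and hydride enters anti to the O–C13 bridge (from the side of the C2'–C1'–C6' bridge), giving the equatorial C4' alcohol syn to the ether bridge.

**Compound list**

1 | 4-methoxy-2-methylphenol | COc1ccc(O)c(C)c1 | starting material
2 | 4,4-dimethoxy-2-methylcyclohexa-2,5-dien-1-one | COC1(OC)C=CC(=O)C(C)=C1 | intermediate
3 | 4-hydroxyphenylboronic acid | OB(O)c1ccc(O)cc1 | starting material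
4 | (5S)-5-(4-hydroxyphenyl)-4,4-dimethoxy-2-methylcyclohex-2-en-1-one | O=C1C[C@@H](c2ccc(O)cc2)C(OC)(OC)C=C1C | intermediate
5 | para-quinol: (5S)-5-(1-hydroxy-4-oxocyclohexa-2,5-dien-1-yl)-4,4-dimethoxy-2-methylcyclohex-2-en-1-one | O=C1C[C@@H](C2(O)C=CC(=O)C=C2)C(OC)(OC)C=C1C | intermediate (not isolated)
6 | spiro keto dienone: cyclohexa-2,5-dienone ring C (C9 carbonyl) spiro at C13 to the 6-oxabicyclo[3.2.1]octane rings D/E; C1' ketone, C4' dimethyl ketal; C2' methyl, C3'–O and C5'–C13 all cis as in 28 | O=C1C=CC2(C=C1)O[C@@H]1C(OC)(OC)[C@H]2CC(=O)[C@@H]1C | intermediate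
7 | C1' alcohol of 6 (hydroxyl on the face of the ether bridge) | O=C1C=CC2(C=C1)O[C@@H]1C(OC)(OC)[C@H]2C[C@H](O)[C@@H]1C | intermediate
8 | C1' triethylsilyl ether of 7 | O=C1C=CC2(C=C1)O[C@@H]1C(OC)(OC)[C@H]2C[C@H](O[Si](CC)(CC)CC)[C@@H]1C | intermediate
9 | lithium enolate (C9–O–Li, C8=C9; C14 saturated exo arm; C13 as in 28) | [Li]OC1=CC[C@]2(C=C1)O[C@@H]1C(OC)(OC)[C@H]2C[C@H](O[Si](CC)(CC)CC)[C@@H]1C | intermediate (not isolated)
10 | mono-alkylated enone: C8–CH2C(O)N(OMe)Me (C8 epimers), C9 ketone, C11=C12, C13 as in 28 | CON(C)C(=O)CC1C[C@]2(C=CC1=O)O[C@@H]1C(OC)(OC)[C@H]2C[C@H](O[Si](CC)(CC)CC)[C@@H]1C | intermediate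
11 | lithium dienolate of 10 (C8=C9–O–Li, C11=C12) | CON(C)C(=O)CC=1C[C@]2(C=CC=1O[Li])O[C@@H]1C(OC)(OC)[C@H]2C[C@H](O[Si](CC)(CC)CC)[C@@H]1C | intermediate (not isolated)
12 | C8-quaternary enone: C8 methyl cis to C13–O, C8 and C13 as in 28 | CON(C)C(=O)C[C@]1(C)C[C@]2(C=CC1=O)O[C@@H]1C(OC)(OC)[C@H]2C[C@H](O[Si](CC)(CC)CC)[C@@H]1C | intermediate
13 | saturated C9 ketone (C11, C12 methylene) | CON(C)C(=O)C[C@]1(C)C[C@]2(CCC1=O)O[C@@H]1C(OC)(OC)[C@H]2C[C@H](O[Si](CC)(CC)CC)[C@@H]1C | intermediate
14 | C9 hydrazone of 13 | CON(C)C(=O)C[C@]1(C)C[C@]2(CCC1=NN)O[C@@H]1C(OC)(OC)[C@H]2C[C@H](O[Si](CC)(CC)CC)[C@@H]1C | intermediate (not isolated)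
15 | C9 vinyl iodide (C9=C11) with C7 Weinreb amide | CON(C)C(=O)C[C@]1(C)C[C@]2(CC=C1I)O[C@@H]1C(OC)(OC)[C@H]2C[C@H](O[Si](CC)(CC)CC)[C@@H]1C | intermediate
16 | 2,2,6-trimethylcyclohexanone (racemic) | CC1CCCC(C)(C)C1=O | starting material
17 | 2,4,6-triisopropylbenzenesulfonohydrazide | CC(C)c1cc(C(C)C)c(S(=O)(=O)NN)c(C(C)C)c1 | starting material
18 | 2,2,6-trimethylcyclohexanone 2,4,6-triisopropylbenzenesulfonylhydrazone | CC1CCCC(C)(C)C1=NNS(=O)(=O)c1c(C(C)C)cc(C(C)C)cc1C(C)C | intermediate
19 | (2,6,6-trimethylcyclohex-1-en-1-yl)lithium | [Li]C1=C(C)CCCC1(C)C | intermediate (not isolated)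
20 | dichloro(2,6,6-trimethylcyclohex-1-en-1-yl)cerium | Cl[Ce](Cl)C1=C(C)CCCC1(C)C | intermediate (not isolated)
21 | seco-B iodo enone: ring A 2,6,6-trimethylcyclohexenyl ketone (C6 carbonyl, C5=C10) joined through C7 to C8 of the C9 vinyl iodide | CC1=C(C(=O)C[C@]2(C)C[C@]3(CC=C2I)O[C@@H]2C(OC)(OC)[C@H]3C[C@H](O[Si](CC)(CC)CC)[C@@H]2C)C(C)(C)CCC1 | intermediate
22 | ring-B-closed 9(11)-ene 6-ketone; C5, C8, C10, C13 as in 28 | O=C1C[C@]2(C)C[C@]3(CC=C2[C@]2(C)CCCC(C)(C)[C@@H]12)O[C@@H]1C(OC)(OC)[C@H]3C[C@H](O[Si](CC)(CC)CC)[C@@H]1C | intermediate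
23 | saturated 6-ketone; C9 as in 28 | O=C1C[C@]2(C)C[C@]3(CC[C@H]2[C@]2(C)CCCC(C)(C)[C@@H]12)O[C@@H]1C(OC)(OC)[C@H]3C[C@H](O[Si](CC)(CC)CC)[C@@H]1C | intermediate
24 | C6 axial alcohol (6S) | O[C@H]1C[C@]2(C)C[C@]3(CC[C@H]2[C@]2(C)CCCC(C)(C)[C@@H]12)O[C@@H]1C(OC)(OC)[C@H]3C[C@H](O[Si](CC)(CC)CC)[C@@H]1C | intermediate
25 | C6 acetate with C1' silyl ether and C4' dimethyl ketal | CC(=O)O[C@H]1C[C@]2(C)C[C@]3(CC[C@H]2[C@]2(C)CCCC(C)(C)[C@@H]12)O[C@@H]1C(OC)(OC)[C@H]3C[C@H](O[Si](CC)(CC)CC)[C@@H]1C | intermediate
26 | C6 acetate with C1' alcohol and C4' ketone | CC(=O)O[C@H]1C[C@]2(C)C[C@]3(CC[C@H]2[C@]2(C)CCCC(C)(C)[C@@H]12)O[C@@H]1C(=O)[C@H]3C[C@H](O)[C@@H]1C | intermediate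
27 | C6 acetate C1',C4' diketone | CC(=O)O[C@H]1C[C@]2(C)C[C@]3(CC[C@H]2[C@]2(C)CCCC(C)(C)[C@@H]12)O[C@@H]1C(=O)[C@H]3CC(=O)[C@@H]1C | intermediate
28 | CNP0188572.2, (5R,6S,8R,9R,10S,13S,2'R,3'S,4'R,5'R) | CC(=O)O[C@H]1C[C@]2(C)C[C@]3(CC[C@H]2[C@]2(C)CCCC(C)(C)[C@@H]12)O[C@@H]1[C@H](O)[C@H]3CC(=O)[C@@H]1C | target

**Step count and risks**

Total step count: 18. Longest linear sequence: 17 (steps 1–9 and 11–18; step 10 is the side branch).

Steps most likely to fail:

1. Step 12. The vinyl radical may be reduced by the stannane before it cyclises, may undergo 1,5-hydrogen transfer, or may close 5-exo at C5 without the vinyl shift. The fallback sets out from 21 and returns at 22. A nickel-catalysed reductive conjugate addition (NiCl2(dme), neocuproine, Mn powder, Et3SiCl, DMF) would add the alkenylnickel formed from the C9 iodide to C10 and trap the enolate as the triethylsilyl enol ether F1. Methanolysis (K2CO3, MeOH) would then give 22.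

2. Step 6. The hydride may discriminate poorly between the two enone arms, or may add 1,2 to the dienone with subsequent aromatisation. The fallback sets out from 8 and returns at 10. A ligand-controlled copper hydride conjugate reduction (Cu(OAc)2, the DTBM-SEGPHOS enantiomer matched to the exo arm, (EtO)2MeSiH, t-BuOH, toluene) would give the mono-reduced enone F2. Deprotonation with LiN(i-Pr)2 would then generate enolate 9 for the same alkylation to 10.

3. Step 18. Chemoselectivity between the two ring-E carbonyls may be lost (over-reduction), or hydride may be delivered from the wrong face. The fallback sets out from 26 and returns at 28. The lone C4' ketone of 26 would first be reduced with NaBH4 to the diol F3. The strained axial C1' carbinol would then be oxidised selectively with one equivalent of CrO3·2C5H5N, since compressed axial alcohols are oxidised fastest.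

Further compounds
F1 | step 12 | C6 triethylsilyl enol ether (C5=C6) of 22 | CC[Si](CC)(CC)OC=1C[C@]2(C)C[C@]3(CC=C2[C@]2(C)CCCC(C)(C)C=12)O[C@@H]1C(OC)(OC)[C@H]3C[C@H](O[Si](CC)(CC)CC)[C@@H]1C
F2 | step 6 | mono-reduced enone (C8, C14 methylene; C9 ketone; C11=C12; C13 as in 28) | O=C1CC[C@]2(C=C1)O[C@@H]1C(OC)(OC)[C@H]2C[C@H](O[Si](CC)(CC)CC)[C@@H]1C
F3 | step 18 | C6 acetate C1',C4' diol | CC(=O)O[C@H]1C[C@]2(C)C[C@]3(CC[C@H]2[C@]2(C)CCCC(C)(C)[C@@H]12)O[C@@H]1[C@H](O)[C@H]3C[C@H](O)[C@@H]1C
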